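**Retrosynthetic overview**

- The strategy rests on the pyrrole being a hidden dimer: its C3–C4 bond joins two identical three-carbon units, each consisting of an indol-3-yl-bearing ring carbon (C3 or C4), the neighbouring ring carbon (C2 or C5) and a carboxyl carbon on it. N1 bridges C2 and C5, and C5–H marks a carboxyl that has been removed.
- Target 13 ⇐ monoacid 12 (protodecarboxylation at the carbon that becomes C5–H) ⇐ symmetric 2,5-diester 11 (hydrolysis of one ester).
- 11 ⇐ dioxo diester 10 + ammonia 8 (Paal–Knorr, N1–C2 and N1–C5) ⇐ two enolates 9 of keto ester 7 joined by iodine (C3–C4), all in one flask.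
- 7 ⇐ keto acid 6 ⇐ azlactone 4 ⇐ aldehyde 1 + N-acetylglycine 2 (Erlenmeyer–Plöchl).
- Ring order: both indoles are bought intact; the pyrrole is the only ring built (step 4).

Key step: step 4

Remark on the chemistry: 6 and 7 are drawn as keto tautomers although they should exist largely as Z-enols; the target has no stereocentre, and the two CH centres of intermediate 10 (meso and racemic forms) disappear on aromatisation.

**Route**

Step 1
Reactants: 1 5-bromo-1H-indole-3-carbaldehyde; 2 N-acetylglycine
Product: 4 (Z)-4-[(1-acetyl-5-bromo-1H-indol-3-yl)methylidene]-2-methyl-1,3-oxazol-5(4H)-one, via 2-methyloxazol-5(4H)-one 3 (not isolated)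
Conditions: Ac2O, NaOAc, 105 °C
Reagents that add atoms: acetic anhydride, CC(=O)OC(C)=O
Why: Erlenmeyer–Plöchl azlactone synthesis, in which Ac2O cyclodehydrates N-acetylglycine to oxazolone 3, whose acidic ring CH2 condenses with the aldehyde under acetate catalysis (Perkin-type); the indole nitrogen is acetylated in the same pot, which makes the vinylogous formamide carbonyl more electrophilic, and the more stable Z-alkene (aryl syn to the ring nitrogen) should result.

Step 2
Reactants: 4 (Z)-4-[(1-acetyl-5-bromo-1H-indol-3-yl)methylidene]-2-methyl-1,3-oxazol-5(4H)-one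
Product: 6 3-(5-bromo-1H-indol-3-yl)-2-oxopropanoic acid, via 2-acetamido-3-(5-bromoindol-3-yl)acrylic acid 5 (not isolated)
Conditions: NaOH (aq., 2.5 M, degassed), reflux, N2; then HCl (aq.), 0 °C
Reagents that add atoms: water, O
Why: Azlactone and enamide hydrolysis (second stage of the Erlenmeyer arylpyruvic acid synthesis), in which hydroxide opens the oxazolone and strips the labile N1-acetyl group to give the salt of 5, whose enamide is then cleaved on heating so that the freed enamine tautomerises to the imine and hydrolyses to the keto acid, which should precipitate on cold acidification; air is excluded because the enolate is prone to oxidation.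

Step 3
Reactants: 6 3-(5-bromo-1H-indol-3-yl)-2-oxopropanoic acid
Product: 7 methyl 3-(5-bromo-1H-indol-3-yl)-2-oxopropanoate
Conditions: MeI (1.1 equiv), KHCO3 (1.0 equiv), DMF, 0 °C to rt, argon
Reagents that add atoms: iodomethane, CI
Why: Carboxylate O-alkylation (SN2), in which one equivalent of KHCO3 ionises only the carboxylic acid, so that iodomethane methylates the carboxylate while the enol OH, the activated CH2 and the indole N–H stay protonated and unreactive.

Step 4
Reactants: 7 methyl 3-(5-bromo-1H-indol-3-yl)-2-oxopropanoate (two molecules); 8 ammonia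
Product: 11 dimethyl 3,4-bis(5-bromo-1H-indol-3-yl)-1H-pyrrole-2,5-dicarboxylate, via sodium enolate of the keto ester 9 (not isolated), via dimethyl 3,4-bis(5-bromo-1H-indol-3-yl)-2,5-dioxohexanedioate 10 (not isolated)
Conditions: NaH (1.0 equiv), THF, 0 °C; I2 (0.5 equiv), THF, −78 °C to rt; then NH3 (7 M in MeOH, excess), AcOH (cat.), 4 Å MS, rt to 50 °C
Reagents that add atoms: none
Why: NaH removes only the doubly activated proton of 7 (indol-3-ylmethyl and α to the ketone; the indole N–H is far less acidic), and half an equivalent of I2 C-iodinates one enolate 9 at that carbon so that a second enolate displaces iodide (or two enolate radicals combine), creating the C3–C4 bond of dioxo diester 10. Ammonia then condenses with one highly electrophilic α-keto ester carbonyl, the resulting enamine nitrogen adds to the second ketone in a 5-exo-trig closure (N1–C2 and N1–C5), and loss of two molecules of water aromatises the pyrrole (Paal–Knorr). The closest known reaction type is the iodine coupling of sodium β-keto ester and arylpyruvate enolates to 1,4-diketones followed by Paal–Knorr condensation with ammonia or primary amines. No stereocentre has to be controlled, because the two CH centres of 10 both become sp2 carbons of the pyrrole. The step needs carbon–carbon coupling in preference to oxygen or indole coupling and no over-oxidation of 10: the soft enolate carbon, the blocked indole C3 positions and slow addition of exactly half an equivalent of I2 at −78 °C should secure this, and the acetate-buffered ammonia should close the ring faster than it ammonolyses the esters.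

Step 5
Reactants: 11 dimethyl 3,4-bis(5-bromo-1H-indol-3-yl)-1H-pyrrole-2,5-dicarboxylate
Product: 12 3,4-bis(5-bromo-1H-indol-3-yl)-5-(methoxycarbonyl)-1H-pyrrole-2-carboxylic acid
Conditions: LiOH·H2O (1.5 equiv), THF/MeOH/H2O, rt to 40 °C; then HCl (aq., 1 M), 0 °C, pH 3
Reagents that add atoms: lithium hydroxide, [Li+].[OH-]
Why: Ester saponification (addition–elimination at the acyl carbon) of a symmetric diester, in which the first lithium carboxylate makes the ring more electron-rich and the molecule anionic, so that hydroxide attacks the remaining ester much more slowly and the reaction can be stopped at the monoacid; aryl bromides and indoles are inert to aqueous LiOH.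

Step 6
Reactants: 12 3,4-bis(5-bromo-1H-indol-3-yl)-5-(methoxycarbonyl)-1H-pyrrole-2-carboxylic acid
Product: 13 methyl 3,4-bis(5-bromo-1H-indol-3-yl)-1H-pyrrole-2-carboxylate (target)
Conditions: TFA, CH2Cl2, rt to 40 °C, argon
Reagents that add atoms: none
Why: Acid-promoted protodecarboxylation of a pyrrole-2-carboxylic acid, in which TFA protonates the ring carbon that carries the carboxyl group (made electron-rich by the pyrrole nitrogen and the adjacent indol-3-yl group), CO2 is lost and the aromatic pyrrole with C5–H is restored, while the methyl ester, the C3-blocked indoles and the aryl bromides should tolerate anhydrous TFA.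

**Compound list**

1 | 5-bromo-1H-indole-3-carbaldehyde | O=Cc1c[nH]c2ccc(Br)cc12 | starting material
2 | N-acetylglycine | CC(=O)NCC(=O)O | starting material
3 | 2-methyl-1,3-oxazol-5(4H)-one | CC1=NCC(=O)O1 | intermediate
4 | (Z)-4-[(1-acetyl-5-bromo-1H-indol-3-yl)methylidene]-2-methyl-1,3-oxazol-5(4H)-one | CC1=N/C(=C\c2cn(C(C)=O)c3ccc(Br)cc23)C(=O)O1 | intermediate
5 | (Z)-2-acetamido-3-(5-bromo-1H-indol-3-yl)prop-2-enoic acid (sodium salt in the flask) | CC(=O)N/C(=C\c1c[nH]c2ccc(Br)cc12)C(=O)O | intermediate
6 | 3-(5-bromo-1H-indol-3-yl)-2-oxopropanoic acid | O=C(O)C(=O)Cc1c[nH]c2ccc(Br)cc12 | intermediate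
7 | methyl 3-(5-bromo-1H-indol-3-yl)-2-oxopropanoate | COC(=O)C(=O)Cc1c[nH]c2ccc(Br)cc12 | intermediate
8 | ammonia | N | starting material
9 | sodium (Z)-1-(5-bromo-1H-indol-3-yl)-3-methoxy-3-oxoprop-1-en-2-olate | COC(=O)/C([O-])=C/c1c[nH]c2ccc(Br)cc12.[Na+] | intermediate
10 | dimethyl 3,4-bis(5-bromo-1H-indol-3-yl)-2,5-dioxohexanedioate (mixture of meso and racemic forms) | COC(=O)C(=O)C(c1c[nH]c2ccc(Br)cc12)C(c1c[nH]c2ccc(Br)cc12)C(=O)C(=O)OC | intermediate
11 | dimethyl 3,4-bis(5-bromo-1H-indol-3-yl)-1H-pyrrole-2,5-dicarboxylate | COC(=O)c1[nH]c(C(=O)OC)c(-c2c[nH]c3ccc(Br)cc23)c1-c1c[nH]c2ccc(Br)cc12 | intermediate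
12 | 3,4-bis(5-bromo-1H-indol-3-yl)-5-(methoxycarbonyl)-1H-pyrrole-2-carboxylic acid | COC(=O)c1[nH]c(C(=O)O)c(-c2c[nH]c3ccc(Br)cc23)c1-c1c[nH]c2ccc(Br)cc12 | intermediate
13 | methyl 3,4-bis(5-bromo-1H-indol-3-yl)-1H-pyrrole-2-carboxylate | COC(=O)c1[nH]cc(-c2c[nH]c3ccc(Br)cc23)c1-c1c[nH]c2ccc(Br)cc12 | target

**Totals**

Total step count: 6. Longest linear sequence: 6 steps (1 to 13).

**Steps most likely to fail**

1. Step 4 (key step). The coupling may be diverted by iodination at oxygen or on the indole rings, by further oxidation of the coupled diketone, or by ammonolysis and retro-Claisen cleavage of the α-keto ester groups before the ring closes. The fallback sets out from keto acid 6 and comes back at diester 11, so that no ester is present while ammonia is in the flask. The acid is converted into its carboxylate enolate dianion with LiN(SiMe3)2 (2.0 equiv) in THF at −78 °C and coupled with I2 (0.5 equiv). This should give 3,4-bis(5-bromo-1H-indol-3-yl)-2,5-dioxohexanedioic acid F1 as its dilithium salt, which is not isolated. Aqueous ammonia at room temperature should then close the ring to 3,4-bis(5-bromo-1H-indol-3-yl)-1H-pyrrole-2,5-dicarboxylic acid F2, collected by cold acidification to pH 3–4. Double esterification with MeI and KHCO3 (2 equiv each) in DMF returns the route to 11.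

2. Step 5. Hydrolysis may run on to the diacid, or stall because hydroxide deprotonates the pyrrole N–H, so that a mixture of diester, monoacid and diacid is obtained. The fallback sets out from diester 11 and comes back at target 13; it also bypasses step 6. KOH in ethylene glycol at 170 °C under argon should saponify both esters and remove both carboxyl groups, passing through the dipotassium salt of 3,4-bis(5-bromo-1H-indol-3-yl)-1H-pyrrole-2,5-dicarboxylic acid F2, to give 3,4-bis(5-bromo-1H-indol-3-yl)-1H-pyrrole F3. Friedel–Crafts acylation with trichloroacetyl chloride (1.05 equiv) and 2,6-lutidine in CH2Cl2 at −20 to 0 °C should attack one free pyrrole α-position only, because the first acyl group deactivates the ring, and give 1-[3,4-bis(5-bromo-1H-indol-3-yl)-1H-pyrrol-2-yl]-2,2,2-trichloroethan-1-one F4. Haloform-type cleavage with NaOMe in MeOH at room temperature then delivers 13.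

3. Step 2. The electron-rich enolate of the keto acid may be degraded oxidatively in hot alkali, or the enamide may hydrolyse incompletely. The fallback sets out from aldehyde 1 and comes back at keto ester 7, avoiding both the free acid and alkali. Boc2O with catalytic DMAP in MeCN should give tert-butyl 5-bromo-3-formyl-1H-indole-1-carboxylate F5. Horner–Wadsworth–Emmons olefination with methyl 2-[(tert-butoxycarbonyl)amino]-2-(dimethoxyphosphoryl)acetate and DBU in CH2Cl2 should give methyl (Z)-3-[5-bromo-1-(tert-butoxycarbonyl)-1H-indol-3-yl]-2-[(tert-butoxycarbonyl)amino]prop-2-enoate F6. TFA in CH2Cl2 at room temperature removes both Boc groups to leave methyl (Z)-2-amino-3-(5-bromo-1H-indol-3-yl)prop-2-enoate F7, which is not isolated; on addition of water it tautomerises to the imine and hydrolyses to 7.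

**Further compounds**

F1 | step 4 | 3,4-bis(5-bromo-1H-indol-3-yl)-2,5-dioxohexanedioic acid | O=C(O)C(=O)C(c1c[nH]c2ccc(Br)cc12)C(c1c[nH]c2ccc(Br)cc12)C(=O)C(=O)O
F2 | step 4 | 3,4-bis(5-bromo-1H-indol-3-yl)-1H-pyrrole-2,5-dicarboxylic acid | O=C(O)c1[nH]c(C(=O)O)c(-c2c[nH]c3ccc(Br)cc23)c1-c1c[nH]c2ccc(Br)cc12
F3 | step 5 | 3,4-bis(5-bromo-1H-indol-3-yl)-1H-pyrrole | c1[nH]cc(-c2c[nH]c3ccc(Br)cc23)c1-c1c[nH]c2ccc(Br)cc12
F4 | step 5 | 1-[3,4-bis(5-bromo-1H-indol-3-yl)-1H-pyrrol-2-yl]-2,2,2-trichloroethan-1-one | O=C(c1[nH]cc(-c2c[nH]c3ccc(Br)cc23)c1-c1c[nH]c2ccc(Br)cc12)C(Cl)(Cl)Cl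
F5 | step 2 | tert-butyl 5-bromo-3-formyl-1H-indole-1-carboxylate | CC(C)(C)OC(=O)n1cc(C=O)c2cc(Br)ccc21
F6 | step 2 | methyl (Z)-3-[5-bromo-1-(tert-butoxycarbonyl)-1H-indol-3-yl]-2-[(tert-butoxycarbonyl)amino]prop-2-enoate | COC(=O)/C(NC(=O)OC(C)(C)C)=C/c1cn(C(=O)OC(C)(C)C)c2ccc(Br)cc12
F7 | step 2 | methyl (Z)-2-amino-3-(5-bromo-1H-indol-3-yl)prop-2-enoate | COC(=O)/C(N)=C/c1c[nH]c2ccc(Br)cc12
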